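## Retrosynthetic overview

1. The oxirane is made last, by tartrate-controlled epoxidation of the C14 allylic alcohol; the exo-methylene comes from an α-phosphonolactone and formaldehyde.
2. The ten-membered ring is closed at C3–C4 by a Nozaki–Hiyama–Kishi reaction of a (Z)-vinyl iodide with the C3 aldehyde.
3. C8–C9 and the 1(10)-olefin come from a phosphoric-acid-catalysed allylboration of a lactone aldehyde with a racemic secondary allylboronate (new), followed by esterification with (R)-2-methylbutanoic acid.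
4. The cis-γ-lactone with C6 and C7 comes from an organocatalytic anti cross-aldol of a racemic 4-oxobutanoate with but-2-ynal, then lactonisation; the alkyne later becomes the (Z)-vinyl iodide.
5. Ring order: γ-lactone first, ten-membered carbocycle second, oxirane last.

Assumption: the SMILES is read literally, i.e. a cis-fused 6,12-olide (H-6/H-7 cis), 4Z olefin, ring-cis 1,10-oxirane, (1R,3S,6S,7R,8R,10R) and a (2R)-2-methylbutanoate. Atoms are labelled C1–C15 in germacrane numbering throughout (C6 lactone carbinol, C8 acyloxy, C3 hydroxy, C14 hydroxymethyl, C15 methyl, C11–C13 acrylate unit).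

## Route

Step 1
Reactants: 1 triethyl phosphonoacetate; 2 allyl bromide
Product: 3 ethyl 2-(diethoxyphosphoryl)pent-4-enoate (racemic)
Conditions: NaH (1.0 equiv), THF, 0 °C; then 2, 0 °C to rt
Reagents that add atoms: none
Why: SN2 C-alkylation of the stabilised phosphonoacetate anion installs the carbons that become C7 and C8.

Step 2
Reactants: 3 ethyl 2-(diethoxyphosphoryl)pent-4-enoate
Product: 4 ethyl 2-(diethoxyphosphoryl)-4-oxobutanoate (racemic)
Conditions: O3, CH2Cl2, −78 °C; then Me2S, −78 °C to rt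
Reagents that add atoms: ozone, O=[O+][O-]
Why: ozonolysis with reductive work-up cleaves the terminal olefin to the C8 aldehyde and leaves the phosphonoacetate untouched.

Step 3
Reactants: 5 but-2-yn-1-ol
Product: 6 but-2-ynal
Conditions: MnO2 (activated, 10 equiv), CH2Cl2, rt; filtered solution used at once
Reagents that add atoms: none
Why: MnO2 oxidation of a propargylic alcohol stops at the ynal.

Step 4
Reactants: 4 ethyl 2-(diethoxyphosphoryl)-4-oxobutanoate; 6 but-2-ynal
Product: 8 diethyl [(4S,5R)-4-formyl-2-oxo-5-(prop-1-yn-1-yl)oxolan-3-yl]phosphonate (cis-lactone aldehyde; C11 epimers), via anti-aldol adduct 7 (not isolated)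
Conditions: (S)-α,α-bis[3,5-bis(trifluoromethyl)phenyl]-2-pyrrolidinemethanol (10 mol%), 4 (2 equiv), 1,4-dioxane, H2O (3 equiv), 4 °C; then PPTS (20 mol%), CH2Cl2, rt
Reagents that add atoms: none
Why: enamine-catalysed direct cross-aldol onto a non-enolisable ynal gives, in the same sense as L-proline cross-aldols, the anti adduct (C7 S, C6 R), and the γ-hydroxy ester then lactonises to the cis-lactone; this sets the first two stereocentres.

Step 5
Reactants: 9 2-bromoprop-2-en-1-ol
Product: 10 [(2-bromoprop-2-en-1-yl)oxy](tert-butyl)dimethylsilane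
Conditions: TBSCl, imidazole, CH2Cl2, 0 °C to rt
Reagents that add atoms: tert-butyldimethylsilyl chloride, CC(C)(C)[Si](C)(C)Cl
Why: standard silylation protects the future C14 hydroxyl.

Step 6
Reactants: 11 3,3-diethoxyprop-1-yne
Product: 12 2,2'-(3,3-diethoxypropane-1,1-diyl)bis(4,4,5,5-tetramethyl-1,3,2-dioxaborolane)
Conditions: HBpin (2.4 equiv), CuCl (5 mol%), DPEphos (5.5 mol%), NaOtBu (10 mol%), toluene, rt
Reagents that add atoms: pinacolborane, B1OC(C)(C)C(C)(C)O1
Why: copper-hydride-catalysed double hydroboration of a terminal alkyne gives the 1,1-diboronate (C1 with C2 and the masked C3 aldehyde).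

Step 7
Reactants: 12 the 1,1-diboronate; 10 the 2-bromoallyl silyl ether
Product: 13 racemic tert-butyl{[5,5-diethoxy-2-methylidene-3-(4,4,5,5-tetramethyl-1,3,2-dioxaborolan-2-yl)pentyl]oxy}dimethylsilane
Conditions: Pd[P(t-Bu)3]2 (5 mol%), KOH (8 M aq., 3 equiv), 1,4-dioxane, rt
Reagents that add atoms: none
Why: chemoselective Suzuki–Miyaura mono-coupling of a geminal bis(boronate) with a vinyl bromide gives the secondary allylboronate; the product boronate is not activated for a second coupling.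

Step 8
Reactants: 8 the cis-lactone aldehyde; 13 the racemic secondary allylboronate
Product: 14 diethyl {(4R,5R)-4-[(1R,3E)-3-({[tert-butyl(dimethyl)silyl]oxy}methyl)-6,6-diethoxy-1-hydroxyhex-3-en-1-yl]-2-oxo-5-(prop-1-yn-1-yl)oxolan-3-yl}phosphonate (C8 R; C2 and C9 cis on the new olefin; C11 epimers)
Conditions: (R)-TRIP [(R)-3,3'-bis(2,4,6-triisopropylphenyl)-1,1'-binaphthyl-2,2'-diyl hydrogen phosphate] (10 mol%), 13 (2.5 equiv), 4 Å MS, toluene, −30 to 0 °C
Reagents that add atoms: none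
Why: Proposed new method: a chiral-phosphoric-acid-catalysed kinetic-resolution allylboration with a racemic secondary allyl pinacolboronate that carries a 2-(silyloxymethyl) substituent, run on an α-branched lactone aldehyde; the acid hydrogen-bonds to a boronate oxygen and the formyl C–H in a closed chair transition state, the α-substituent sits axial (avoiding the pinacol methyls and A(1,2) strain with the 2-substituent) so the trisubstituted olefin forms with C2 cis to C9, and the catalyst pairs re-face attack (C8 R, the sense that gives (R)-1-phenylbut-3-en-1-ol from benzaldehyde) with the (R)-boronate while the (S)-boronate is left behind; the closest known reactions are phosphoric-acid-catalysed allylboration of aldehydes with allyl and crotyl pinacolboronates and the kinetic resolution of 2-unsubstituted secondary allylboronates to Z-homoallylic alcohols.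

Step 9
Reactants: 15 tiglic acid
Product: 16 (2R)-2-methylbutanoic acid
Conditions: H2 (4 atm), Ru(OAc)2[(R)-H8-BINAP] (0.5 mol%), MeOH, rt
Reagents that add atoms: none
Why: asymmetric hydrogenation of an α,β-unsaturated acid with a Ru–biaryl-diphosphine carboxylate complex; the (R)-ligand gives the (R)-acid.

Step 10
Reactants: 14 the homoallylic alcohol; 16 (2R)-2-methylbutanoic acid
Product: 17 (1R,3E)-3-({[tert-butyl(dimethyl)silyl]oxy}methyl)-1-[(2R,3R)-4-(diethoxyphosphoryl)-5-oxo-2-(prop-1-yn-1-yl)oxolan-3-yl]-6,6-diethoxyhex-3-en-1-yl (2R)-2-methylbutanoate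
Conditions: 16 (1.5 equiv), DCC (1.6 equiv), DMAP (0.2 equiv), CH2Cl2, 0 °C
Reagents that add atoms: none
Why: Steglich esterification at low temperature acylates the C8 hydroxyl before it can translactonise onto C12, and fixes the 6,12-olide.

Step 11
Reactants: 17 the alkynyl ester
Product: 19 (1R,3E)-3-({[tert-butyl(dimethyl)silyl]oxy}methyl)-1-{(2R,3R)-4-(diethoxyphosphoryl)-2-[(1Z)-2-iodoprop-1-en-1-yl]-5-oxooxolan-3-yl}-6,6-diethoxyhex-3-en-1-yl (2R)-2-methylbutanoate, via Z-vinylsilane 18 (not isolated)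
Conditions: [Cp*Ru(MeCN)3]PF6 (3 mol%), BnMe2SiH (1.3 equiv), CH2Cl2, 0 °C to rt; solvent exchange; NIS (1.5 equiv), 2,6-lutidine, HFIP, 0 °C
Reagents that add atoms: N-iodosuccinimide, O=C1CCC(=O)N1I; benzyldimethylsilane, C[SiH](C)Cc1ccccc1 (its silicon is carried only by 18)
Why: Ru-catalysed trans-hydrosilylation places silicon on the alkyne carbon distal to the propargylic oxygen (C4) anti to the new C5–H, and ipso-iododesilylation with retention gives the (Z)-vinyl iodide with iodine cis to C6.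

Step 12
Reactants: 19 the vinyl iodide
Product: 20 (1R,3E)-1-{(2R,3R)-4-(diethoxyphosphoryl)-2-[(1Z)-2-iodoprop-1-en-1-yl]-5-oxooxolan-3-yl}-3-(hydroxymethyl)-6-oxohex-3-en-1-yl (2R)-2-methylbutanoate
Conditions: TFA/H2O (9:1), CH2Cl2, 0 °C; crude used at once
Reagents that add atoms: water, O
Why: aqueous acid hydrolyses the diethyl acetal to the C3 aldehyde and cleaves the primary silyl ether in one operation; the β,γ-unsaturated aldehyde is used immediately to avoid conjugation.

Step 13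
Reactants: 20 the iodo hydroxy aldehyde
Product: 21 (1(10)E,3S,4Z,6S,7R,8R)-11-(diethoxyphosphoryl)-3,14-dihydroxygermacra-1(10),4-dien-6,12-olid-8-yl (2R)-2-methylbutanoate (C11 epimers)
Conditions: CrCl2 (10 equiv), NiCl2 (2 mol%), DMSO/THF (3:1), rt, 20 added over 12 h to 2 mM
Reagents that add atoms: none
Why: intramolecular Nozaki–Hiyama–Kishi reaction forms C3–C4 and the ten-membered ring with retention of the Z olefin; the (3S) carbinol is expected from addition to the exposed aldehyde face of the folded chain (two cis units and the cis-lactone), which has to be confirmed experimentally.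

Step 14
Reactants: 21 the macrocyclic phosphonolactone
Product: 22 (1(10)E,3S,4Z,6S,7R,8R)-3,14-dihydroxygermacra-1(10),4,11(13)-trien-6,12-olid-8-yl (2R)-2-methylbutanoate
Conditions: aq. HCHO (37%, 10 equiv), K2CO3 (3 equiv), THF/H2O, 0 °C to rt
Reagents that add atoms: formaldehyde, C=O
Why: Horner–Wadsworth–Emmons olefination of the α-phosphonolactone with formaldehyde gives the α-methylene lactone under conditions mild enough for the ester and free hydroxyls; both C11 epimers converge.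

Step 15
Reactants: 22 the macrocyclic triene diol
Product: 23 (1R,3S,4Z,6S,7R,8R,10R)-1,10-epoxy-3,14-dihydroxygermacra-4,11(13)-dien-6,12-olid-8-yl (2R)-2-methylbutanoate (CNP0356520.2)
Conditions: Ti(OiPr)4 (20 mol%), D-(−)-diisopropyl tartrate (24 mol%), t-BuOOH (2 equiv, decane), 4 Å MS, CH2Cl2, −20 °C
Reagents that add atoms: tert-butyl hydroperoxide, CC(C)(C)OO
Why: Sharpless asymmetric epoxidation of the primary (E)-allylic alcohol; D-(−)-tartrate delivers oxygen to the face that gives (1R,10R), while the secondary C3 allylic alcohol (cis-substituted olefin) and the acrylate react far more slowly.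

## Compound list

1 | triethyl phosphonoacetate | CCOC(=O)CP(=O)(OCC)OCC | starting material
2 | allyl bromide | C=CCBr | starting material
3 | ethyl 2-(diethoxyphosphoryl)pent-4-enoate (racemic) | CCOC(=O)C(CC=C)P(=O)(OCC)OCC | intermediate
4 | ethyl 2-(diethoxyphosphoryl)-4-oxobutanoate (racemic) | CCOC(=O)C(CC=O)P(=O)(OCC)OCC | intermediate
5 | but-2-yn-1-ol | CC#CCO | starting material
6 | but-2-ynal | CC#CC=O | intermediate
7 | ethyl (3S,4R)-2-(diethoxyphosphoryl)-3-formyl-4-hydroxyhept-5-ynoate (anti-aldol adduct, not isolated) | CCOC(=O)C(P(=O)(OCC)OCC)[C@H](C=O)[C@@H](O)C#CC | intermediate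
8 | diethyl [(4S,5R)-4-formyl-2-oxo-5-(prop-1-yn-1-yl)oxolan-3-yl]phosphonate | CCOP(=O)(OCC)C1C(=O)O[C@@H](C#CC)[C@H]1C=O | intermediate
9 | 2-bromoprop-2-en-1-ol | C=C(Br)CO | starting material
10 | [(2-bromoprop-2-en-1-yl)oxy](tert-butyl)dimethylsilane | C=C(Br)CO[Si](C)(C)C(C)(C)C | intermediate
11 | 3,3-diethoxyprop-1-yne | C#CC(OCC)OCC | starting material
12 | 2,2'-(3,3-diethoxypropane-1,1-diyl)bis(4,4,5,5-tetramethyl-1,3,2-dioxaborolane) | CCOC(OCC)CC(B1OC(C)(C)C(C)(C)O1)B1OC(C)(C)C(C)(C)O1 | intermediate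
13 | racemic tert-butyl{[5,5-diethoxy-2-methylidene-3-(4,4,5,5-tetramethyl-1,3,2-dioxaborolan-2-yl)pentyl]oxy}dimethylsilane | CCOC(OCC)CC(B1OC(C)(C)C(C)(C)O1)C(=C)CO[Si](C)(C)C(C)(C)C | intermediate
14 | diethyl {(4R,5R)-4-[(1R,3E)-3-({[tert-butyl(dimethyl)silyl]oxy}methyl)-6,6-diethoxy-1-hydroxyhex-3-en-1-yl]-2-oxo-5-(prop-1-yn-1-yl)oxolan-3-yl}phosphonate | CCOP(=O)(OCC)C1C(=O)O[C@@H](C#CC)[C@H]1[C@H](O)C/C(CO[Si](C)(C)C(C)(C)C)=C\CC(OCC)OCC | intermediate
15 | tiglic acid, (2E)-2-methylbut-2-enoic acid | C/C=C(\C)C(=O)O | starting material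
16 | (2R)-2-methylbutanoic acid | CC[C@@H](C)C(=O)O | intermediate
17 | (1R,3E)-3-({[tert-butyl(dimethyl)silyl]oxy}methyl)-1-[(2R,3R)-4-(diethoxyphosphoryl)-5-oxo-2-(prop-1-yn-1-yl)oxolan-3-yl]-6,6-diethoxyhex-3-en-1-yl (2R)-2-methylbutanoate | CCOP(=O)(OCC)C1C(=O)O[C@@H](C#CC)[C@H]1[C@H](OC(=O)[C@H](C)CC)C/C(CO[Si](C)(C)C(C)(C)C)=C\CC(OCC)OCC | intermediate
18 | analogue of 19 with (1Z)-2-[benzyl(dimethyl)silyl]prop-1-en-1-yl in place of the iodopropenyl group (Z-vinylsilane, not isolated) | CCOP(=O)(OCC)C1C(=O)O[C@@H](/C=C(/C)[Si](C)(C)Cc2ccccc2)[C@H]1[C@H](OC(=O)[C@H](C)CC)C/C(CO[Si](C)(C)C(C)(C)C)=C\CC(OCC)OCC | intermediate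
19 | (1R,3E)-3-({[tert-butyl(dimethyl)silyl]oxy}methyl)-1-{(2R,3R)-4-(diethoxyphosphoryl)-2-[(1Z)-2-iodoprop-1-en-1-yl]-5-oxooxolan-3-yl}-6,6-diethoxyhex-3-en-1-yl (2R)-2-methylbutanoate | CCOP(=O)(OCC)C1C(=O)O[C@@H](/C=C(/C)I)[C@H]1[C@H](OC(=O)[C@H](C)CC)C/C(CO[Si](C)(C)C(C)(C)C)=C\CC(OCC)OCC | intermediate
20 | (1R,3E)-1-{(2R,3R)-4-(diethoxyphosphoryl)-2-[(1Z)-2-iodoprop-1-en-1-yl]-5-oxooxolan-3-yl}-3-(hydroxymethyl)-6-oxohex-3-en-1-yl (2R)-2-methylbutanoate | CCOP(=O)(OCC)C1C(=O)O[C@@H](/C=C(/C)I)[C@H]1[C@H](OC(=O)[C@H](C)CC)C/C(CO)=C\CC=O | intermediate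
21 | (1(10)E,3S,4Z,6S,7R,8R)-11-(diethoxyphosphoryl)-3,14-dihydroxygermacra-1(10),4-dien-6,12-olid-8-yl (2R)-2-methylbutanoate (C11 epimers) | CCOP(=O)(OCC)C1C(=O)O[C@H]2/C=C(/C)[C@@H](O)C/C=C(/CO)C[C@@H](OC(=O)[C@H](C)CC)[C@@H]12 | intermediate
22 | (1(10)E,3S,4Z,6S,7R,8R)-3,14-dihydroxygermacra-1(10),4,11(13)-trien-6,12-olid-8-yl (2R)-2-methylbutanoate | C=C1C(=O)O[C@H]2/C=C(/C)[C@@H](O)C/C=C(/CO)C[C@@H](OC(=O)[C@H](C)CC)[C@@H]12 | intermediate
23 | (1R,3S,4Z,6S,7R,8R,10R)-1,10-epoxy-3,14-dihydroxygermacra-4,11(13)-dien-6,12-olid-8-yl (2R)-2-methylbutanoate | C=C1C(=O)O[C@H]2/C=C(/C)[C@@H](O)C[C@H]3O[C@@]3(CO)C[C@@H](OC(=O)[C@H](C)CC)[C@@H]12 | target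

## Step count and risks

Total step count: 15. Longest linear sequence: 10 steps (1, 2, 4, 8, 10, 11, 12, 13, 14, 15).

**Step 8 (the proposed new allylboration).** The 2-substituted secondary boronate may react sluggishly, the phosphonate may bind the acid catalyst, or the aldehyde's own facial bias may oppose the catalyst. The fallback uses known chemistry and sets out from 12, 10 and 8. The coupling of 12 with 10 is run enantioselectively (Pd(OAc)2, a chiral monodentate phosphoramidite ligand, aq. KOH, THF) to give the single enantiomer tert-butyl{[(3R)-5,5-diethoxy-2-methylidene-3-(4,4,5,5-tetramethyl-1,3,2-dioxaborolan-2-yl)pentyl]oxy}dimethylsilane F1. This is warmed with 8 in toluene without any catalyst. The stereospecific chair-like allylboration of an enantioenriched α-substituted pinacol allylboronate (axial α-substituent, chirality transfer from C1 to C8) then gives the same alcohol, and the route is rejoined at 14.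

**Step 13 (ring closure and the C3 configuration).** The ten-membered ring may close with poor diastereoselectivity at C3. The fallback sets out from 19 and sets C3 by reagent control.
- Only the acetal is hydrolysed (PPTS, acetone/H2O) to the 14-O-silyl iodo aldehyde F2.
- The same CrCl2/NiCl2 cyclisation gives the macrocyclic 14-O-silyl C3-alcohol mixture F3.
- Dess–Martin oxidation gives the macrocyclic 14-O-silyl 3-ketone F4.
- Corey–Bakshi–Shibata reduction with (R)-Me-CBS and catecholborane (the enone's alkenyl group as the large substituent) gives the 14-O-silyl (3S)-alcohol F5.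
- HF·pyridine removes the silyl group, and the route is rejoined at 21.

**Step 15 (epoxidation on the macrocycle).** The tartrate-preferred face of the 1(10)-olefin may be the transannularly shielded one. The fallback sets out from 19 and epoxidises before ring closure, where reagent control is uncontested.
- HF·pyridine removes the silyl ether to give the acyclic allylic alcohol acetal F6.
- Sharpless epoxidation with D-(−)-diisopropyl tartrate gives the (1R,10R)-epoxy alcohol acetal F7.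
- Neutral transacetalisation (I2, 10 mol%, acetone) frees the aldehyde as the epoxy hydroxy aldehyde F8.
- CrCl2/NiCl2 cyclisation gives the macrocyclic epoxy phosphonolactone F9.
- The formaldehyde/K2CO3 olefination of step 14 then gives the target, and the route is rejoined at 23.

Further compounds
F1 | step 8 | tert-butyl{[(3R)-5,5-diethoxy-2-methylidene-3-(4,4,5,5-tetramethyl-1,3,2-dioxaborolan-2-yl)pentyl]oxy}dimethylsilane | CCOC(OCC)C[C@@H](B1OC(C)(C)C(C)(C)O1)C(=C)CO[Si](C)(C)C(C)(C)C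
F2 | step 13 | (1R,3E)-3-({[tert-butyl(dimethyl)silyl]oxy}methyl)-1-{(2R,3R)-4-(diethoxyphosphoryl)-2-[(1Z)-2-iodoprop-1-en-1-yl]-5-oxooxolan-3-yl}-6-oxohex-3-en-1-yl (2R)-2-methylbutanoate | CCOP(=O)(OCC)C1C(=O)O[C@@H](/C=C(/C)I)[C@H]1[C@H](OC(=O)[C@H](C)CC)C/C(CO[Si](C)(C)C(C)(C)C)=C\CC=O
F3 | step 13 | 14-O-tert-butyldimethylsilyl ether of 21 as a mixture of C3 epimers | CCOP(=O)(OCC)C1C(=O)O[C@H]2/C=C(/C)C(O)C/C=C(/CO[Si](C)(C)C(C)(C)C)C[C@@H](OC(=O)[C@H](C)CC)[C@@H]12
F4 | step 13 | (1(10)E,4Z,6S,7R,8R)-14-[tert-butyl(dimethyl)silyl]oxy-11-(diethoxyphosphoryl)-3-oxogermacra-1(10),4-dien-6,12-olid-8-yl (2R)-2-methylbutanoate | CCOP(=O)(OCC)C1C(=O)O[C@H]2/C=C(/C)C(=O)C/C=C(/CO[Si](C)(C)C(C)(C)C)C[C@@H](OC(=O)[C@H](C)CC)[C@@H]12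
F5 | step 13 | 14-O-tert-butyldimethylsilyl ether of 21, (3S) | CCOP(=O)(OCC)C1C(=O)O[C@H]2/C=C(/C)[C@@H](O)C/C=C(/CO[Si](C)(C)C(C)(C)C)C[C@@H](OC(=O)[C@H](C)CC)[C@@H]12
F6 | step 15 | (1R,3E)-1-{(2R,3R)-4-(diethoxyphosphoryl)-2-[(1Z)-2-iodoprop-1-en-1-yl]-5-oxooxolan-3-yl}-6,6-diethoxy-3-(hydroxymethyl)hex-3-en-1-yl (2R)-2-methylbutanoate | CCOP(=O)(OCC)C1C(=O)O[C@@H](/C=C(/C)I)[C@H]1[C@H](OC(=O)[C@H](C)CC)C/C(CO)=C\CC(OCC)OCC
F7 | step 15 | (1R,10R)-1,10-epoxide of F6 (C3 diethyl acetal, C14 hydroxyl free) | CCOP(=O)(OCC)C1C(=O)O[C@@H](/C=C(/C)I)[C@H]1[C@H](OC(=O)[C@H](C)CC)C[C@]2(CO)O[C@@H]2CC(OCC)OCC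
F8 | step 15 | (1R,10R)-1,10-epoxide of 20 (C3 aldehyde, C14 hydroxyl free) | CCOP(=O)(OCC)C1C(=O)O[C@@H](/C=C(/C)I)[C@H]1[C@H](OC(=O)[C@H](C)CC)C[C@]2(CO)O[C@@H]2CC=O
F9 | step 15 | (1R,3S,4Z,6S,7R,8R,10R)-11-(diethoxyphosphoryl)-1,10-epoxy-3,14-dihydroxygermacr-4-en-6,12-olid-8-yl (2R)-2-methylbutanoate (C11 epimers) | CCOP(=O)(OCC)C1C(=O)O[C@H]2/C=C(/C)[C@@H](O)C[C@H]3O[C@@]3(CO)C[C@@H](OC(=O)[C@H](C)CC)[C@@H]12
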